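**Retrosynthetic overview** (locants follow the 1-benzofuran-2-one numbering of the target: C3a, C4, C5, C6, C7, C7a)
1. Target 20 ⇐ bicyclic lactone diol 12 by O4 silylation, O7 isobutyrylation, Eschenmoser α-methylenation, SeO2 hydroxylation of the isopropenyl methyl, and desilylation.
2. 12 ⇐ chiral bis(boronate) 4 + hydroxy aldehyde 7 in one flask: allylboration (C4–C5 bond), acetal unmasking, intramolecular allylboration (C6–C7 bond, closes the cyclohexane, sets the quaternary carbon), then lactonisation (O1–C2, closes the γ-lactone).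
3. 7 ⇐ D-proline cross-aldol of tert-butyl 4-oxobutanoate with dimethoxyacetaldehyde (sets C3a and C7a). 4 ⇐ enantioselective 1,2-diboration of (Z)-triene 3 ⇐ methacrolein (iodo-Wittig, vinyl coupling).
4. Ring order: nothing is cyclic before step 5; there the carbocycle forms first and the lactone second, in the same operation.

Assumption: the (S,S)-TADDOL-derived phosphonite is taken to give the (2S)-bis(boronate) 4; if the catalyst's facial sense is the opposite, the (R,R)-ligand is used.

**Step 1**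
Reactants: 1 2-methylprop-2-enal (methacrolein)
Product: 2 (3Z)-4-iodo-2-methylpenta-1,3-diene
Conditions: EtPPh3I, n-BuLi, THF, −78 °C; I2, −78 °C; NaN(SiMe3)2, −20 °C; then 1, −78 °C to rt
Reagents that add atoms: ethyltriphenylphosphonium iodide, CC[P+](c1ccccc1)(c1ccccc1)c1ccccc1.[I-]; iodine, II
Why: Stork–Zhao-type Wittig olefination with the α-iodo ylide Ph3P=C(I)CH3 is kinetically Z-selective (iodine cis to the aldehyde-derived isopropenyl group), which fixes the alkene geometry needed later.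

**Step 2**
Reactants: 2 (3Z)-4-iodo-2-methylpenta-1,3-diene
Product: 3 (3Z)-3,5-dimethylhexa-1,3,5-triene
Conditions: CH2=CHMgBr, Pd(PPh3)4 (3 mol %), THF, 0 °C to rt
Reagents that add atoms: vinylmagnesium bromide, C=C[Mg]Br
Why: Kumada–Corriu coupling of an alkenyl iodide under zerovalent palladium catalysis proceeds with retention of geometry, so the vinyl group ends up cis to the isopropenyl group.

**Step 3**
Reactants: 3 (3Z)-3,5-dimethylhexa-1,3,5-triene
Product: 4 2,2'-[(2S,3Z)-3,5-dimethylhexa-3,5-diene-1,2-diyl]bis(4,4,5,5-tetramethyl-1,3,2-dioxaborolane)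
Conditions: B2pin2, Pt(dba)3 (3 mol %), (S,S)-3,5-diethylphenyl-TADDOL phenylphosphonite (6 mol %), THF, 60 °C
Reagents that add atoms: bis(pinacolato)diboron, CC1(C)OB(OC1(C)C)B1OC(C)(C)C(C)(C)O1
Why: Zerovalent-platinum-catalysed enantioselective 1,2-diboration of a cis-substituted 1,3-diene: the (Z)-substituent and the 3-methyl group block the s-cis conformer needed for 1,4-addition, so B2pin2 adds across the unhindered vinyl group (not the 1,1-disubstituted terminus) and the chiral phosphonite sets the (S) C–B centre.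

**Step 4**
Reactants: 5 tert-butyl 4-oxobutanoate; 6 2,2-dimethoxyacetaldehyde
Product: 7 tert-butyl (3R,4S)-3-formyl-4-hydroxy-5,5-dimethoxypentanoate
Conditions: D-proline (20 mol %), DMF, 4 °C, 5 added over 24 h to 6 (60 wt % in H2O, 3 equiv)
Reagents that add atoms: none
Why: Proline-catalysed direct cross-aldol reaction (enamine catalysis): the activated acetal aldehyde acts only as acceptor, and D-proline gives the anti adduct, setting C3 (R) and C4 (S) of 7, the future C3a and C7a; the tert-butyl ester keeps the γ-hydroxy ester open.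

**Step 5**
Reactants: 4 2,2'-[(2S,3Z)-3,5-dimethylhexa-3,5-diene-1,2-diyl]bis(4,4,5,5-tetramethyl-1,3,2-dioxaborolane); 7 tert-butyl (3R,4S)-3-formyl-4-hydroxy-5,5-dimethoxypentanoate
Product: 12 (3aS,4R,5S,6S,7R,7aS)-6-ethenyl-4,7-dihydroxy-6-methyl-5-(prop-1-en-2-yl)hexahydro-1-benzofuran-2(3H)-one, via borate adduct 8 (not isolated), via hydroxy aldehyde 9 (not isolated), via triol ester 10 (not isolated), via triol acid 11 (not isolated)
Conditions: CH2Cl2, rt, 24 h; then TFA–H2O–CH2Cl2 (5:1:5), 0 °C to rt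
Reagents that add atoms: water, O
Why: Proposed new method: a one-flask extension of the tandem diene-diboration/double allylboration of 1,4-dicarbonyls (closest known reaction type), in which first the α-chiral secondary allylboronate of 4 adds to the free aldehyde of 7 through a chair transition state with the α-CH2Bpin group equatorial and the (Z)-isopropenyl group axial, transferring the C–B chirality to C4 and C5 (trans, reagent control) and leaving an (E)-γ,γ-disubstituted allyl-Bpin, then aqueous TFA unmasks the acetal and the aldehyde is trapped by intramolecular allylboration through a trans-decalin-like chair–chair transition state that keeps the C3a, C4 and C5 substituents equatorial and so fixes C7 (OH equatorial) and the quaternary C6 (vinyl equatorial, methyl axial), and finally TFA cleaves the tert-butyl ester and the acid closes onto the axial C7a hydroxyl because the cis-fused γ-lactone is favoured over the trans-fused one at O4.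

**Step 6**
Reactants: 12 (3aS,4R,5S,6S,7R,7aS)-6-ethenyl-4,7-dihydroxy-6-methyl-5-(prop-1-en-2-yl)hexahydro-1-benzofuran-2(3H)-one
Product: 13 (3aR,4R,5S,6S,7R,7aS)-4-[(tert-butyldimethylsilyl)oxy]-6-ethenyl-7-hydroxy-6-methyl-5-(prop-1-en-2-yl)hexahydro-1-benzofuran-2(3H)-one
Conditions: TBSOTf (1.05 equiv), 2,6-lutidine, CH2Cl2, −78 °C
Reagents that add atoms: tert-butyldimethylsilyl trifluoromethanesulfonate, CC(C)(C)[Si](C)(C)OS(=O)(=O)C(F)(F)F
Why: Kinetic silylation of the less hindered hydroxyl: O7 is flanked by the quaternary C6 and the axial lactone oxygen, so one equivalent of silyl triflate at low temperature should take O4 (the 3a descriptor changes only because of CIP priorities).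

**Step 7**
Reactants: 13 (3aR,4R,5S,6S,7R,7aS)-4-[(tert-butyldimethylsilyl)oxy]-6-ethenyl-7-hydroxy-6-methyl-5-(prop-1-en-2-yl)hexahydro-1-benzofuran-2(3H)-one
Product: 14 (3aR,4R,5S,6S,7R,7aS)-4-[(tert-butyldimethylsilyl)oxy]-6-ethenyl-6-methyl-2-oxo-5-(prop-1-en-2-yl)octahydro-1-benzofuran-7-yl 2-methylpropanoate
Conditions: (i-PrCO)2O, 4-(dimethylamino)pyridine, Et3N, CH2Cl2, 40 °C
Reagents that add atoms: isobutyric anhydride, CC(C)C(=O)OC(=O)C(C)C
Why: Nucleophilic-catalysis (Steglich-type) acylation of the only free hydroxyl; the neopentyl-like position needs excess anhydride and warming, and no stereocentre is touched.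

**Step 8**
Reactants: 14 (3aR,4R,5S,6S,7R,7aS)-4-[(tert-butyldimethylsilyl)oxy]-6-ethenyl-6-methyl-2-oxo-5-(prop-1-en-2-yl)octahydro-1-benzofuran-7-yl 2-methylpropanoate
Product: 18 (3aR,4R,5S,6S,7R,7aS)-4-[(tert-butyldimethylsilyl)oxy]-6-ethenyl-6-methyl-3-methylidene-2-oxo-5-(prop-1-en-2-yl)octahydro-1-benzofuran-7-yl 2-methylpropanoate, via lithium enolate 15 (not isolated), via Mannich base 16 (not isolated), via methiodide salt 17 (not isolated)
Conditions: LiN(SiMe3)2 (1.1 equiv), THF, −78 °C; Me2N=CH2 I (Eschenmoser's salt), −78 to 0 °C; MeI, MeOH, rt; aq NaHCO3, CH2Cl2, rt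
Reagents that add atoms: Eschenmoser's salt (N,N-dimethylmethyleneiminium iodide), C=[N+](C)C.[I-]
Why: Eschenmoser methylenation: the lactone α-CH2 is more acidic and far less hindered than the isobutyrate α-CH, so it is enolised selectively, and the Mannich reaction, N-methylation and Hofmann-type elimination install the exocyclic methylene without touching C3a.

**Step 9**
Reactants: 18 (3aR,4R,5S,6S,7R,7aS)-4-[(tert-butyldimethylsilyl)oxy]-6-ethenyl-6-methyl-3-methylidene-2-oxo-5-(prop-1-en-2-yl)octahydro-1-benzofuran-7-yl 2-methylpropanoate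
Product: 19 (3aR,4R,5S,6S,7R,7aS)-4-[(tert-butyldimethylsilyl)oxy]-6-ethenyl-5-(3-hydroxyprop-1-en-2-yl)-6-methyl-3-methylidene-2-oxooctahydro-1-benzofuran-7-yl 2-methylpropanoate
Conditions: SeO2 (0.5 equiv), t-BuOOH (3 equiv), CH2Cl2, rt
Reagents that add atoms: tert-butyl hydroperoxide, CC(C)(C)OO; selenium dioxide, O=[Se]=O
Why: SeO2-catalysed allylic hydroxylation (ene reaction then [2,3]-sigmatropic shift): the isopropenyl group is the only nucleophilic alkene with allylic hydrogens (the vinyl group has none, the acrylate is electron-poor), and the methyl hydrogens react rather than the ring methine, whose C–H lies in the alkene plane, as in the oxidation of isopulegol-type trans-2-isopropenylcyclohexanols.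

**Step 10**
Reactants: 19 (3aR,4R,5S,6S,7R,7aS)-4-[(tert-butyldimethylsilyl)oxy]-6-ethenyl-5-(3-hydroxyprop-1-en-2-yl)-6-methyl-3-methylidene-2-oxooctahydro-1-benzofuran-7-yl 2-methylpropanoate
Product: 20 (3aS,4R,5S,6S,7R,7aS)-6-ethenyl-4-hydroxy-5-(3-hydroxyprop-1-en-2-yl)-6-methyl-3-methylidene-2-oxooctahydro-1-benzofuran-7-yl 2-methylpropanoate (target)
Conditions: HF·pyridine, pyridine, THF, 0 °C to rt
Reagents that add atoms: none
Why: Fluoride-driven desilylation under buffered, non-basic conditions leaves the α-methylene lactone and the isobutyrate intact and cannot trigger translactonisation or acyl migration.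

**Compound list**
1 | 2-methylprop-2-enal (methacrolein) | C=C(C)C=O | starting material
2 | (3Z)-4-iodo-2-methylpenta-1,3-diene | C=C(C)/C=C(\I)C | intermediate
3 | (3Z)-3,5-dimethylhexa-1,3,5-triene | C=C/C(C)=C\C(C)=C | intermediate
4 | 2,2'-[(2S,3Z)-3,5-dimethylhexa-3,5-diene-1,2-diyl]bis(4,4,5,5-tetramethyl-1,3,2-dioxaborolane) | CC1(C)OB(C[C@H](B2OC(C)(C)C(C)(C)O2)/C(C)=C\C(C)=C)OC1(C)C | intermediate
5 | tert-butyl 4-oxobutanoate | CC(C)(C)OC(=O)CCC=O | starting material
6 | 2,2-dimethoxyacetaldehyde | COC(OC)C=O | starting material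
7 | tert-butyl (3R,4S)-3-formyl-4-hydroxy-5,5-dimethoxypentanoate | COC(OC)[C@@H](O)[C@@H](CC(=O)OC(C)(C)C)C=O | intermediate
8 | borate adduct (not isolated): tert-butyl (6E)-3-(1-hydroxy-2,2-dimethoxyethyl)-6-methyl-4-(pinacolboryloxy)-8-(pinacolboryl)-5-(prop-1-en-2-yl)oct-6-enoate; its four stereocentres become C3a, C4, C5 and C7a of 12 | COC(OC)[C@@H](O)[C@@H](CC(=O)OC(C)(C)C)[C@H](OB1OC(C)(C)C(C)(C)O1)[C@@H](C(=C)C)/C(C)=C/CB1OC(C)(C)C(C)(C)O1 | intermediate
9 | hydroxy aldehyde (not isolated, rests largely as its five-membered lactol): tert-butyl (6E)-4-hydroxy-3-(1-hydroxy-2-oxoethyl)-6-methyl-8-(pinacolboryl)-5-(prop-1-en-2-yl)oct-6-enoate, configuration as in 8 | O=C[C@@H](O)[C@@H](CC(=O)OC(C)(C)C)[C@H](O)[C@@H](C(=C)C)/C(C)=C/CB1OC(C)(C)C(C)(C)O1 | intermediate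
10 | triol ester (not isolated): tert-butyl 2-[4-ethenyl-2,5,6-trihydroxy-4-methyl-3-(prop-1-en-2-yl)cyclohexyl]acetate, ring configuration as in 12 | C=C[C@@]1(C)[C@H](C(=C)C)[C@@H](O)[C@H](CC(=O)OC(C)(C)C)[C@H](O)[C@@H]1O | intermediate
11 | triol acid (not isolated): 2-[4-ethenyl-2,5,6-trihydroxy-4-methyl-3-(prop-1-en-2-yl)cyclohexyl]acetic acid, ring configuration as in 12 | C=C[C@@]1(C)[C@H](C(=C)C)[C@@H](O)[C@H](CC(=O)O)[C@H](O)[C@@H]1O | intermediate
12 | (3aS,4R,5S,6S,7R,7aS)-6-ethenyl-4,7-dihydroxy-6-methyl-5-(prop-1-en-2-yl)hexahydro-1-benzofuran-2(3H)-one (cis-fused lactone) | C=C[C@@]1(C)[C@H](C(=C)C)[C@@H](O)[C@@H]2CC(=O)O[C@@H]2[C@@H]1O | intermediate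
13 | (3aR,4R,5S,6S,7R,7aS)-4-[(tert-butyldimethylsilyl)oxy]-6-ethenyl-7-hydroxy-6-methyl-5-(prop-1-en-2-yl)hexahydro-1-benzofuran-2(3H)-one | C=C[C@@]1(C)[C@H](C(=C)C)[C@@H](O[Si](C)(C)C(C)(C)C)[C@@H]2CC(=O)O[C@@H]2[C@@H]1O | intermediate
14 | (3aR,4R,5S,6S,7R,7aS)-4-[(tert-butyldimethylsilyl)oxy]-6-ethenyl-6-methyl-2-oxo-5-(prop-1-en-2-yl)octahydro-1-benzofuran-7-yl 2-methylpropanoate | C=C[C@@]1(C)[C@H](C(=C)C)[C@@H](O[Si](C)(C)C(C)(C)C)[C@@H]2CC(=O)O[C@@H]2[C@@H]1OC(=O)C(C)C | intermediate
15 | lithium enolate of 14 (not isolated), ring configuration as in 14 | C=C[C@@]1(C)[C@H](C(=C)C)[C@@H](O[Si](C)(C)C(C)(C)C)[C@@H]2C=C(O[Li])O[C@@H]2[C@@H]1OC(=O)C(C)C | intermediate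
16 | Mannich base (not isolated): 3-[(dimethylamino)methyl] derivative of 14, C3 epimers | C=C[C@@]1(C)[C@H](C(=C)C)[C@@H](O[Si](C)(C)C(C)(C)C)[C@@H]2C(CN(C)C)C(=O)O[C@@H]2[C@@H]1OC(=O)C(C)C | intermediate
17 | methiodide salt (not isolated): 3-[(trimethylammonio)methyl] derivative of 14, iodide | C=C[C@@]1(C)[C@H](C(=C)C)[C@@H](O[Si](C)(C)C(C)(C)C)[C@@H]2C(C[N+](C)(C)C)C(=O)O[C@@H]2[C@@H]1OC(=O)C(C)C.[I-] | intermediate
18 | (3aR,4R,5S,6S,7R,7aS)-4-[(tert-butyldimethylsilyl)oxy]-6-ethenyl-6-methyl-3-methylidene-2-oxo-5-(prop-1-en-2-yl)octahydro-1-benzofuran-7-yl 2-methylpropanoate | C=C[C@@]1(C)[C@H](C(=C)C)[C@@H](O[Si](C)(C)C(C)(C)C)[C@@H]2C(=C)C(=O)O[C@@H]2[C@@H]1OC(=O)C(C)C | intermediate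
19 | (3aR,4R,5S,6S,7R,7aS)-4-[(tert-butyldimethylsilyl)oxy]-6-ethenyl-5-(3-hydroxyprop-1-en-2-yl)-6-methyl-3-methylidene-2-oxooctahydro-1-benzofuran-7-yl 2-methylpropanoate | C=C[C@@]1(C)[C@H](C(=C)CO)[C@@H](O[Si](C)(C)C(C)(C)C)[C@@H]2C(=C)C(=O)O[C@@H]2[C@@H]1OC(=O)C(C)C | intermediate
20 | (3aS,4R,5S,6S,7R,7aS)-6-ethenyl-4-hydroxy-5-(3-hydroxyprop-1-en-2-yl)-6-methyl-3-methylidene-2-oxooctahydro-1-benzofuran-7-yl 2-methylpropanoate | C=C[C@@]1(C)[C@H](C(=C)CO)[C@@H](O)[C@@H]2C(=C)C(=O)O[C@@H]2[C@@H]1OC(=O)C(C)C | target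

**Totals**
Total step count: 10. Longest linear sequence: 9 (steps 1, 2, 3, 5, 6, 7, 8, 9, 10); the aldol branch (step 4) joins at step 5.

**Three steps most likely to fail**

Step 5. The acid stage carries several risks at once. The γ-hydroxy aldehyde 9 rests as a lactol, the allylboronate and the isopropenyl group sit in aqueous TFA, and lactonisation could go to the equatorial O4 instead of the axial O7a. The fallback differentiates the two hydroxyls before any ring exists, so the lactone can only close at O7a. It sets out from 7, which is silylated (TESCl, imidazole, DMF, 0 °C) to tert-butyl (3R,4S)-3-formyl-5,5-dimethoxy-4-[(triethylsilyl)oxy]pentanoate F1. Allylboration with 4 (CH2Cl2, rt, neutral work-up) gives the isolated allylboronate alcohol F2, which is silylated (TBSOTf, 2,6-lutidine, −78 °C) to its TBS ether F3. Aqueous HCl–THF then removes the TES group and the acetal and closes the carbocycle by allylboration with O4 blocked (no lactol), and brief anhydrous TFA–CH2Cl2 at 0 °C closes the lactone. Both rings still form in that one operation. The fallback comes back to the route at 13, so step 6 is not needed on this path.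

Step 6. The preference for O4 over O7 may be only modest. The fallback differentiates by selective deacylation instead of selective silylation. It sets out from 12, which is acylated at both hydroxyls (excess isobutyric anhydride, 4-(dimethylamino)pyridine, 40 °C) to the bis-isobutyrate F4. The less hindered O4 ester is removed with Mg(OMe)2 in MeOH at rt (mild acid work-up re-closes any opened lactone) to give the 7-isobutyrate alcohol F5. Silylation with TBSOTf and 2,6-lutidine then comes back to the route at 14.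

Step 9. The SeO2 oxidation may stall, over-oxidise to the enal, or attack the ring methine. The fallback replaces direct hydroxylation by chlorination and substitution. It sets out from 18, which undergoes ene-type allylic chlorination (Ca(OCl)2, solid CO2, CH2Cl2–H2O, 0 °C) at the isopropenyl group to give the allylic chloride F6. Displacement with HCO2Na and catalytic n-Bu4NI in DMF at 40 °C gives the allylic formate F7; direct and allylic substitution lead to the same product on this 2-substituted allyl system. Methanolysis with NaHCO3 in MeOH at 0 °C, which the isobutyrate survives, comes back to the route at 19.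

**Further compounds**
F1 | step 5 | tert-butyl (3R,4S)-3-formyl-5,5-dimethoxy-4-[(triethylsilyl)oxy]pentanoate | COC(OC)[C@@H](O[Si](CC)(CC)CC)[C@@H](CC(=O)OC(C)(C)C)C=O
F2 | step 5 | allylboronate alcohol: tert-butyl (6E)-3-[2,2-dimethoxy-1-(triethylsilyloxy)ethyl]-4-hydroxy-6-methyl-8-(pinacolboryl)-5-(prop-1-en-2-yl)oct-6-enoate, configuration as in 8 | COC(OC)[C@@H](O[Si](CC)(CC)CC)[C@@H](CC(=O)OC(C)(C)C)[C@H](O)[C@@H](C(=C)C)/C(C)=C/CB1OC(C)(C)C(C)(C)O1
F3 | step 5 | TBS ether of F2 (4-O-tert-butyldimethylsilyl) | COC(OC)[C@@H](O[Si](CC)(CC)CC)[C@@H](CC(=O)OC(C)(C)C)[C@H](O[Si](C)(C)C(C)(C)C)[C@@H](C(=C)C)/C(C)=C/CB1OC(C)(C)C(C)(C)O1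
F4 | step 6 | bis-isobutyrate: 6-ethenyl-6-methyl-2-oxo-5-(prop-1-en-2-yl)octahydro-1-benzofuran-4,7-diyl bis(2-methylpropanoate), ring configuration as in 12 | C=C[C@@]1(C)[C@H](C(=C)C)[C@@H](OC(=O)C(C)C)[C@@H]2CC(=O)O[C@@H]2[C@@H]1OC(=O)C(C)C
F5 | step 6 | (3aS,4R,5S,6S,7R,7aS)-6-ethenyl-4-hydroxy-6-methyl-2-oxo-5-(prop-1-en-2-yl)octahydro-1-benzofuran-7-yl 2-methylpropanoate | C=C[C@@]1(C)[C@H](C(=C)C)[C@@H](O)[C@@H]2CC(=O)O[C@@H]2[C@@H]1OC(=O)C(C)C
F6 | step 9 | allylic chloride: 5-(3-chloroprop-1-en-2-yl) analogue of 18, ring configuration as in 18 | C=C[C@@]1(C)[C@H](C(=C)CCl)[C@@H](O[Si](C)(C)C(C)(C)C)[C@@H]2C(=C)C(=O)O[C@@H]2[C@@H]1OC(=O)C(C)C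
F7 | step 9 | allylic formate: 5-[3-(formyloxy)prop-1-en-2-yl] analogue of 18, ring configuration as in 18 | C=C[C@@]1(C)[C@H](C(=C)COC=O)[C@@H](O[Si](C)(C)C(C)(C)C)[C@@H]2C(=C)C(=O)O[C@@H]2[C@@H]1OC(=O)C(C)C
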